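Assumption: all five starting materials are catalogue items in the stated enantiomeric form.

## Retrosynthetic overview

1. The target is cut by a Heck disconnection in the triene, between the second and third chain carbons counted from the ring. This gives a vinyl carbinol that already carries the upper amide, plus the (2E,4E)-5-iododienamide of the aminocyclopentenone (ring C, bought intact).
2. The vinyl carbinol enamide comes from a copper-catalysed C–N coupling of a 2-iodo-4,5-dihydroxy-4-vinylcyclohexenone with a primary dienamide. The dienamide is made from hex-1-ene by asymmetric hydroformylation, Wittig and HWE reactions.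
3. The dihydroxy enone comes from a 2-alkoxy-2-vinyl-5-hydroxycyclohex-3-enone by hydroxyl-directed 1,3-anti reduction followed by allylic oxidation.
4. Key disconnection: this cyclohexenone (ring A) comes from a one-carbon ring enlargement, a 1,2-shift of the ring vinyl carbon in a 1-(1-alkoxyallenyl)cyclopent-2-enol. That carbinol is made from (R)-4-hydroxycyclopentenone and a lithiated alkoxyallene derived from propargyl alcohol.
5. Ring order: the five-membered carbocycle is bought and enlarged to ring A, which is the only ring-forming event.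

## Route

Step 1
Reactants: 1 prop-2-yn-1-ol
Product: 2 1-methoxy-4-[(prop-2-yn-1-yloxy)methyl]benzene (PMB propargyl ether)
Conditions: NaH (1.1 equiv), 4-methoxybenzyl chloride, Bu4NI (cat.), THF, 0 °C to rt
Reagents that add atoms: 4-methoxybenzyl chloride, COc1ccc(CCl)cc1
Why: Williamson ether synthesis, in which the alkoxide forms selectively over the acetylide and is alkylated by the activated benzylic chloride.

Step 2
Reactants: 3 (4R)-4-hydroxycyclopent-2-en-1-one
Product: 4 (4R)-4-(triethylsilyloxy)cyclopent-2-en-1-one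
Conditions: Et3SiCl, imidazole, CH2Cl2, 0 °C
Reagents that add atoms: chlorotriethylsilane, CC[Si](Cl)(CC)CC
Why: Imidazole-promoted silylation of the secondary allylic alcohol leaves the stereocentre untouched and installs a group that survives nBuLi but is lost in acidic methanol.

Step 3
Reactants: 2 PMB propargyl ether; 4 TES-protected hydroxy enone
Product: 7 (1S,4R)-1-{1-[(4-methoxyphenyl)methoxy]propa-1,2-dien-1-yl}-4-(triethylsilyloxy)cyclopent-2-en-1-ol, via PMB allenyl ether 5 (not isolated), via 1-lithio allenyl ether 6 (not isolated)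
Conditions: 2 (1.3 equiv), KOtBu (0.2 equiv), THF, rt; nBuLi (1.3 equiv), −78 °C; 4, −78 °C; H2O; Et3N-washed silica
Reagents that add atoms: none
Why: Base-catalysed propargyl-to-allenyl ether isomerisation, alpha-lithiation of the alkoxyallene and 1,2-addition of the hard organolithium to the enone carbonyl, with attack on the face opposite the silyloxy group setting the carbinol centre (1S), and the minor epimer removed by chromatography.

Step 4
Reactants: 7 allenyl cyclopentenol
Product: 9 (2S,5R)-2-ethenyl-5-hydroxy-2-[(4-methoxyphenyl)methoxy]cyclohex-3-en-1-one, via ring-enlarged TES ether 8 (not isolated)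
Conditions: Tf2NH (5 mol %), 4 Å MS, CH2Cl2 (0.02 M), −78 °C; then MeOH, −78 to 0 °C; Et3N quench
Reagents that add atoms: none
Why: Proposed new method: proton transfer to the central allene carbon of 7 gives an alkoxy-stabilised allyl cation next to the tertiary carbinol; the ring vinyl carbon, a better migrating group than the CH2 flanked by the silyloxy carbon, shifts 1,2 to it while the hydroxyl collapses to the ketone and returns the proton, and consumption of the allene makes the five-to-six enlargement irreversible; the shift runs through the rotamer with the two C–O dipoles opposed and the small ether oxygen beside the ring CH2, so the carbinol configuration is relayed to the new quaternary centre (2S), and methanol then removes the silyl group; the closest known reaction types are the acid-catalysed semipinacol enlargement of 1-(1-alkoxyvinyl)cyclobutanols and the palladium hydride enlargement of 1-(1-alkoxyallenyl)cyclobutanols, neither of which has been shown for an unstrained cyclopentenol or for a migrating ring alkene carbon.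

Step 5
Reactants: 9 beta-hydroxy ketone
Product: 10 (1R,3R,6S)-6-ethenyl-6-[(4-methoxyphenyl)methoxy]cyclohex-4-ene-1,3-diol
Conditions: Me4NBH(OAc)3 (5 equiv), MeCN/AcOH 1:1, −30 °C; aq NaHCO3
Reagents that add atoms: none
Why: Evans–Saksena hydroxyl-directed reduction, in which the free allylic hydroxyl binds boron and delivers hydride to its own face of the ketone, giving the 1,3-anti diol whose new carbinol (1R) is cis to the PMB-protected tertiary oxygen, an attack that is also anti to the pseudoaxial C–O bond (polar Felkin–Anh).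

Step 6
Reactants: 10 mono-PMB triol
Product: 12 (4S,5R)-4-ethenyl-4,5-dihydroxycyclohex-2-en-1-one, via enone PMB ether 11 (not isolated)
Conditions: MnO2 (15 equiv), CH2Cl2, rt, 2 h; then DDQ (0.3 equiv), H2O (10 equiv), rt
Reagents that add atoms: none
Why: MnO2 oxidises only the allylic secondary alcohol, and DDQ, recycled by the same MnO2, then cleaves the PMB ether by benzylic hydride abstraction and hydrolysis, both being known oxidations that leave the two carbinol centres untouched.

Step 7
Reactants: 12 dihydroxy vinyl enone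
Product: 13 (4S,5R)-4-ethenyl-4,5-dihydroxy-2-iodocyclohex-2-en-1-one
Conditions: I2 (1.5 equiv), pyridine/CH2Cl2 1:1, 0 °C to rt
Reagents that add atoms: iodine, II
Why: Johnson alpha-iodination (conjugate addition of pyridine, iodination of the enolate, elimination) works on 4,4-disubstituted cyclohexenones and tolerates free alcohols and an isolated vinyl group.

Step 8
Reactants: 14 hex-1-ene
Product: 15 (2R)-2-methylhexanal
Conditions: Rh(acac)(CO)2 (0.4 mol %), BOBPHOS (0.5 mol %, the enantiomer that gives the R aldehyde), CO/H2 1:1 (5 bar), toluene, 16 °C; fractional distillation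
Reagents that add atoms: carbon monoxide, [C-]#[O+]
Why: Branched-selective asymmetric hydroformylation of an unbiased 1-alkene (about 3:1 branched to linear and about 93% ee for this alkene) sets the methyl-bearing stereocentre (R), and the higher-boiling heptanal is removed by distillation.

Step 9
Reactants: 15 (2R)-2-methylhexanal
Product: 16 (2E,4R)-2,4-dimethyloct-2-enal
Conditions: Ph3P=C(CH3)CHO (1.2 equiv), toluene, 90 °C
Reagents that add atoms: 2-(triphenylphosphoranylidene)propanal, CC(C=O)=P(c1ccccc1)(c1ccccc1)c1ccccc1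
Why: Wittig olefination with a stabilised, non-basic ylide gives the E trisubstituted enal without epimerising the alpha stereocentre.

Step 10
Reactants: 16 (2E,4R)-2,4-dimethyloct-2-enal
Product: 17 (2E,4E,6R)-4,6-dimethyldeca-2,4-dienamide
Conditions: (EtO)2P(O)CH2CONH2, NaH, THF, 0 °C to rt; recrystallisation
Reagents that add atoms: diethyl (2-amino-2-oxoethyl)phosphonate, CCOP(=O)(CC(N)=O)OCC
Why: Horner–Wadsworth–Emmons olefination gives the E alkene and the primary amide in one operation, and recrystallising the solid amide raises the enantiomeric purity.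

Step 11
Reactants: 13 iodo enone; 17 primary dienamide
Product: 18 (2E,4E,6R)-N-[(3S,4R)-3-ethenyl-3,4-dihydroxy-6-oxocyclohex-1-en-1-yl]-4,6-dimethyldeca-2,4-dienamide
Conditions: CuI (0.2 equiv), MeNHCH2CH2NHMe (0.4 equiv), Cs2CO3 (1.5 equiv), THF, 50 °C
Reagents that add atoms: none
Why: Goldberg–Buchwald copper-catalysed amidation of a vinyl iodide replaces iodine by the amide nitrogen at the same carbon, and the alpha-iodo enone is an activated partner that couples at moderate temperature.

Step 12
Reactants: 19 methyl (2E)-4-oxobut-2-enoate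
Product: 20 methyl (2E,4E)-5-iodopenta-2,4-dienoate
Conditions: CrCl2 (6 equiv), CHI3 (2 equiv), THF, 0 °C
Reagents that add atoms: iodoform, IC(I)I
Why: Takai olefination converts the aldehyde into the E vinyl iodide through a gem-dichromium species and leaves the enoate untouched.

Step 13
Reactants: 20 iodo dienoate
Product: 21 (2E,4E)-5-iodopenta-2,4-dienoic acid
Conditions: LiOH, THF/H2O 3:1, 0 °C to rt; 1 M HCl to pH 3
Reagents that add atoms: lithium hydroxide, [Li+].[OH-]
Why: Ester saponification under mild conditions keeps both alkene geometries and the vinyl iodide.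

Step 14
Reactants: 21 iodo dienoic acid; 22 2-amino-3-hydroxycyclopent-2-en-1-one
Product: 24 (2E,4E)-N-(2-hydroxy-5-oxocyclopent-1-en-1-yl)-5-iodopenta-2,4-dienamide, via acid chloride 23 (not isolated)
Conditions: (COCl)2, DMF (cat.), CH2Cl2, 0 °C; concentrate; 22, pyridine, CH2Cl2, 0 °C to rt
Reagents that add atoms: none
Why: Acylation of the amine with the acid chloride gives the amide, and any O-acyl isomer moves to nitrogen under the reaction conditions.

Step 15
Reactants: 18 vinyl carbinol enamide; 24 iodo dienamide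
Product: 25 (2E,4E,6R)-N-[(3S,4R)-3,4-dihydroxy-3-[(1E,3E,5E)-7-[(2-hydroxy-5-oxocyclopent-1-en-1-yl)amino]-7-oxohepta-1,3,5-trien-1-yl]-6-oxocyclohex-1-en-1-yl]-4,6-dimethyldeca-2,4-dienamide (target)
Conditions: Pd(OAc)2 (0.1 equiv), Bu4NCl (1 equiv), NaHCO3 (3 equiv), DMF, 35 °C, dark; pH 5 buffer work-up
Reagents that add atoms: none
Why: Heck vinylation under Jeffery conditions, in which syn insertion at the unhindered terminal CH2 and syn beta-hydride elimination give the new E alkene, the iodide keeps its geometry, and the fully substituted carbinol carbon prevents isomerisation to a ketone.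

## Compound list

1 | prop-2-yn-1-ol | C#CCO | starting material
2 | 1-methoxy-4-[(prop-2-yn-1-yloxy)methyl]benzene | C#CCOCc1ccc(OC)cc1 | intermediate
3 | (4R)-4-hydroxycyclopent-2-en-1-one | O=C1C=C[C@H](O)C1 | starting material
4 | (4R)-4-(triethylsilyloxy)cyclopent-2-en-1-one | O=C1C=C[C@H](O[Si](CC)(CC)CC)C1 | intermediate
5 | 1-methoxy-4-[(propa-1,2-dien-1-yloxy)methyl]benzene | C=C=COCc1ccc(OC)cc1 | intermediate
6 | {1-[(4-methoxyphenyl)methoxy]propa-1,2-dien-1-yl}lithium | [Li]C(=C=C)OCc1ccc(OC)cc1 | intermediate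
7 | (1S,4R)-1-{1-[(4-methoxyphenyl)methoxy]propa-1,2-dien-1-yl}-4-(triethylsilyloxy)cyclopent-2-en-1-ol | O[C@]1(C(=C=C)OCc2ccc(OC)cc2)C=C[C@H](O[Si](CC)(CC)CC)C1 | intermediate
8 | (2S,5R)-2-ethenyl-2-[(4-methoxyphenyl)methoxy]-5-(triethylsilyloxy)cyclohex-3-en-1-one | O=C1C[C@@H](O[Si](CC)(CC)CC)C=C[C@@]1(OCc2ccc(OC)cc2)C=C | intermediate
9 | (2S,5R)-2-ethenyl-5-hydroxy-2-[(4-methoxyphenyl)methoxy]cyclohex-3-en-1-one | O=C1C[C@@H](O)C=C[C@@]1(OCc2ccc(OC)cc2)C=C | intermediate
10 | (1R,3R,6S)-6-ethenyl-6-[(4-methoxyphenyl)methoxy]cyclohex-4-ene-1,3-diol | O[C@@H]1C[C@@H](O)C=C[C@@]1(OCc2ccc(OC)cc2)C=C | intermediate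
11 | (4S,5R)-4-ethenyl-5-hydroxy-4-[(4-methoxyphenyl)methoxy]cyclohex-2-en-1-one | O=C1C=C[C@@](OCc2ccc(OC)cc2)(C=C)[C@H](O)C1 | intermediate
12 | (4S,5R)-4-ethenyl-4,5-dihydroxycyclohex-2-en-1-one | O=C1C=C[C@@](O)(C=C)[C@H](O)C1 | intermediate
13 | (4S,5R)-4-ethenyl-4,5-dihydroxy-2-iodocyclohex-2-en-1-one | O=C1C(I)=C[C@@](O)(C=C)[C@H](O)C1 | intermediate
14 | hex-1-ene | C=CCCCC | starting material
15 | (2R)-2-methylhexanal | CCCC[C@@H](C)C=O | intermediate
16 | (2E,4R)-2,4-dimethyloct-2-enal | CCCC[C@@H](C)/C=C(C)/C=O | intermediate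
17 | (2E,4E,6R)-4,6-dimethyldeca-2,4-dienamide | CCCC[C@@H](C)/C=C(C)/C=C/C(N)=O | intermediate
18 | (2E,4E,6R)-N-[(3S,4R)-3-ethenyl-3,4-dihydroxy-6-oxocyclohex-1-en-1-yl]-4,6-dimethyldeca-2,4-dienamide | CCCC[C@@H](C)/C=C(C)/C=C/C(=O)NC1=C[C@@](O)(C=C)[C@H](O)CC1=O | intermediate
19 | methyl (2E)-4-oxobut-2-enoate | COC(=O)/C=C/C=O | starting material
20 | methyl (2E,4E)-5-iodopenta-2,4-dienoate | COC(=O)/C=C/C=C/I | intermediate
21 | (2E,4E)-5-iodopenta-2,4-dienoic acid | OC(=O)/C=C/C=C/I | intermediate
22 | 2-amino-3-hydroxycyclopent-2-en-1-one | NC1=C(O)CCC1=O | starting material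
23 | (2E,4E)-5-iodopenta-2,4-dienoyl chloride | ClC(=O)/C=C/C=C/I | intermediate
24 | (2E,4E)-N-(2-hydroxy-5-oxocyclopent-1-en-1-yl)-5-iodopenta-2,4-dienamide | O=C(/C=C/C=C/I)NC1=C(O)CCC1=O | intermediate
25 | CNP0284264.2 | CCCC[C@@H](C)/C=C(C)/C=C/C(=O)NC1=C[C@@](O)(/C=C/C=C/C=C/C(=O)NC2=C(O)CCC2=O)[C@H](O)CC1=O | target

## Step count and risks

Total steps: 15. Longest linear sequence: 8 (step 1 or 2, then 3, 4, 5, 6, 7, 11, 15).

**Risk 1, step 4 (the proposed new ring enlargement).**
- The cation may lose the PMB group to give the hydroxy vinyl ketone.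
- The carbinol may ionise and cyclise in a Nazarov manner.
- The ring CH2 may migrate instead of the vinyl carbon.
- The other rotamer may react and give the epimer at the quaternary centre.

The fallback sets out from 17 and comes back at 18. It takes ring A from an arene by the known quinone monoketal epoxide chemistry of this antibiotic family. 3-Bromophenol F1 is oxidised with PhI(OAc)2 (2.2 equiv) in MeOH to 3-bromo-4,4-dimethoxycyclohexa-2,5-dien-1-one F2. Coupling with 17 (Pd2(dba)3, Xantphos, Cs2CO3, dioxane) gives the amido quinone monoketal F3. Phase-transfer epoxidation follows, using tBuOOH, NaOH and N-benzylcinchonidinium chloride or its cinchoninium counterpart, whichever gives the (1R,6S) series. This oxidises the unsubstituted enone bond to the epoxy ketone F4. CH2=CHMgBr (3 equiv, THF, −78 °C) adds to the ketone anti to the epoxide to give the vinyl carbinol F5. Montmorillonite K10 in CH2Cl2 frees the ketone to give the epoxyquinol F6. Finally Na[PhSeB(OEt)3] (from PhSeSePh and NaBH4 in EtOH, with AcOH) opens the alpha,beta-epoxy ketone reductively at the alpha carbon to give 18.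

**Risk 2, step 11.** Warm carbonate can trigger retro-aldol epimerisation or E1cB loss of the free aldol hydroxyl of 13 or 18, giving the quinol.

The fallback sets out from 13 and comes back at 18, and it removes the free aldol unit before the C–N bond is made. 2,2-Dimethoxypropane and PPTS in CH2Cl2 convert 13 into the iodo enone acetonide F7. The CuI/diamine coupling with 17 then gives the enamide acetonide F8. PPTS in MeOH at 40 °C releases 18.

**Risk 3, step 15.** The polyene may isomerise, the iodide may homocouple, or the hindered vinyl carbinol may insert slowly.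

The fallback sets out from 18 and comes back at 25, and it replaces the Heck reaction by two bond-specific couplings. Cross metathesis of 18 with vinylboronic acid pinacol ester (second-generation Hoveyda–Grubbs catalyst, CH2Cl2, 40 °C) gives the (E)-alkenylboronate F9. Suzuki–Miyaura coupling with 24 (Pd(PPh3)4, K3PO4, THF/H2O, rt, dark) then gives 25.

## Further compounds

F1 | step 4 | 3-bromophenol | Oc1cccc(Br)c1
F2 | step 4 | 3-bromo-4,4-dimethoxycyclohexa-2,5-dien-1-one | COC1(OC)C=CC(=O)C=C1Br
F3 | step 4 | (2E,4E,6R)-N-(6,6-dimethoxy-3-oxocyclohexa-1,4-dien-1-yl)-4,6-dimethyldeca-2,4-dienamide | CCCC[C@@H](C)/C=C(C)/C=C/C(=O)NC1=CC(=O)C=CC1(OC)OC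
F4 | step 4 | (2E,4E,6R)-N-[(1R,6S)-5,5-dimethoxy-2-oxo-7-oxabicyclo[4.1.0]hept-3-en-4-yl]-4,6-dimethyldeca-2,4-dienamide | CCCC[C@@H](C)/C=C(C)/C=C/C(=O)NC1=CC(=O)[C@@H]2O[C@@H]2C1(OC)OC
F5 | step 4 | (2E,4E,6R)-N-[(1S,5S,6R)-5-ethenyl-5-hydroxy-2,2-dimethoxy-7-oxabicyclo[4.1.0]hept-3-en-3-yl]-4,6-dimethyldeca-2,4-dienamide | CCCC[C@@H](C)/C=C(C)/C=C/C(=O)NC1=C[C@@](O)(C=C)[C@@H]2O[C@@H]2C1(OC)OC
F6 | step 4 | (2E,4E,6R)-N-[(1S,5S,6R)-5-ethenyl-5-hydroxy-2-oxo-7-oxabicyclo[4.1.0]hept-3-en-3-yl]-4,6-dimethyldeca-2,4-dienamide | CCCC[C@@H](C)/C=C(C)/C=C/C(=O)NC1=C[C@@](O)(C=C)[C@@H]2O[C@@H]2C1=O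
F7 | step 11 | (3aS,7aR)-3a-ethenyl-5-iodo-2,2-dimethyl-7,7a-dihydro-3aH-1,3-benzodioxol-6-one | O=C1C(I)=C[C@]2(C=C)OC(C)(C)O[C@@H]2C1
F8 | step 11 | (2E,4E,6R)-N-[(3aS,7aR)-3a-ethenyl-2,2-dimethyl-6-oxo-7,7a-dihydro-3aH-1,3-benzodioxol-5-yl]-4,6-dimethyldeca-2,4-dienamide | CCCC[C@@H](C)/C=C(C)/C=C/C(=O)NC1=C[C@]2(C=C)OC(C)(C)O[C@@H]2CC1=O
F9 | step 15 | (2E,4E,6R)-N-{(3S,4R)-3,4-dihydroxy-6-oxo-3-[(E)-2-(4,4,5,5-tetramethyl-1,3,2-dioxaborolan-2-yl)ethenyl]cyclohex-1-en-1-yl}-4,6-dimethyldeca-2,4-dienamide | CCCC[C@@H](C)/C=C(C)/C=C/C(=O)NC1=C[C@@](O)(/C=C/B2OC(C)(C)C(C)(C)O2)[C@H](O)CC1=O
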